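The runs come from a simulation for substances that don't exist; scatter was added.

Before charging the east flask I looked at one ratio, partner charged over substrate charged. It was 2.00 in the spring run and 1.00 in the midnight run, but east was to have 0.240. I call this ratio the cover, and east's stood below both earlier runs. My choice was whether east was worth charging or the row should stop at west.

all flasks: free catalyst 1.5 mM
- spring: substrate 0.30 M; coupling partner 0.60 M; second catalyst 1 mM; run made earlier
- midnight: substrate 0.30 M; coupling partner 0.30 M; second catalyst 1.5 mM; run made earlier
- south-west: substrate 0.30 M; coupling partner 0.600 M; second catalyst 1.5 mM; time 5.0 h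
- north-east: substrate 0.60 M; coupling partner 0.600 M; second catalyst 1.5 mM; time 5.0 h
- west: substrate 1.2 M; coupling partner 0.600 M; second catalyst 1.5 mM; time 5.0 h
- east: substrate 2.5 M; coupling partner 0.600 M; second catalyst 1.5 mM; time 5.0 h

- spring (time / h: target / %, substrate / %): 0.250: 1.0, 52.9; 0.500: 2.9, 33.4; 1.33: 9.9, 13.7; 3.00: 21.6, 5.9
- midnight (time / h: target / %, substrate / %): 0.833: 4.9, 18.1; 1.50: 9.9, 7.9; 2.50: 16.5, 3.4; 3.00: 20.1, 2.7

(scatter of a reading: 0.3 percentage points)

- the analysis behind the earlier runs scatters by 0.3 percentage points, standard deviation
- "hardly changes" means that all values lie within two and a half points (for a concentration: within two and a half percent of the largest)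

1. [target] at the end for south-west, north-east, west, east, in this order
2. how that number moves from the first to the last of them (rises, then falls / falls, then rises / rises all the way / falls all the way / hardly changes)

After 3.00 h the spring run showed 5.9% substrate and 21.6% target, so 72.5% of the charge stood in forms that were not read. I took one partner per target, so target, in percent of the substrate charged, stops at the cover. Below a cover of one, partner becomes the limiting reagent. For east that ceiling was 0.600 M, and across north-east, west and east it stayed at 0.600 M, so extra substrate raised no ceiling. This is a ceiling of my own and not a forecast of the row. I meant to charge east if it promised clearly more target than west.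

The forecast gave 0.14 M, 0.175 M, 0.19 M and 0.195 M, a row that rises all the way, on the ground that “target rises a little and then flattens”.

The flasks gave 0.120 M, 0.206 M, 0.282 M and 0.257 M: the row rises, then falls.

    substrate + free catalyst → free catalyst + intermediate (k = 0.470 M⁻¹ s⁻¹)
    coupling partner + second catalyst + intermediate → second catalyst + target (k = 0.0800 M⁻² s⁻¹)
    coupling partner + free catalyst → spent catalyst (k = 8.00 × 10⁻⁴ M⁻¹ s⁻¹)
    substrate + coupling partner → uncatalysed product (k = 2.30 × 10⁻⁴ M⁻¹ s⁻¹)

South-west's 0.120 M, at a cover of 2.00, came in part from two things acting together: the reading at 5.00 h, where 50.0 h gives 0.202 M, and the step to spent catalyst, without which it stands at 0.153 M. East had 0.75% of its partner left at 5.00 h, and its cover of 24.0% had gone to two takers: target 10.3% and uncatalysed product 13.5% of the substrate charged. Without that second taker east's target stands at 0.577 M instead of 0.257 M, so it is a part of the reason for the fall. West, with a cover of 50.0% and 12% of its partner left, held target 23.5% and uncatalysed product 20.2%. Target's share of that pair was 53.8% in west and 43.3% in east.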